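**Retrosynthetic overview**

1. The route rests on the γ-lactone that is cis-fused to the cyclohexene: its ring oxygen sits on the spiro carbinol carbon (shared with the pyrrolidine), its β-carbon is the adjacent ring-fusion CH, and the next ring carbon carries the free OH, so that three contiguous ring carbons bear O, C, O, the pattern left when an oxygen-tethered radical adds across a ring alkene and the far end is capped by oxygen.
2. Last disconnections: N–CH2 (azepine, intramolecular N-alkylation by a 4-chlorobutyl arm) and C=N (pyrrolidine, condensation of the side-arm amine with the ring ketone), which together give the tetrasubstituted enamine.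
3. Key disconnection: the lactone Cα–C(ring fusion) bond and the C–OH bond, both made from a 2-bromopropanal mixed acetal of a tertiary cyclohex-3-enol by 5-exo radical cyclisation and TEMPO capture.
4. The acetal precursor comes from (S)-4-ethylcyclohex-2-enone (desymmetrised 4-ethylcyclohexanone) by α′-oxygenation, allyl addition, oxidation to the α-ketol, ketone alkylation with the four-carbon chain, and conversion of allyl into the Boc-amino butyrolactone arm by a sulfinimine vinylogous Mannich reaction.
5. Ring order: cyclohexene (from the start) → arm butyrolactone → fused lactol/lactone (key step) → pyrroline → azepine.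

Key step: step 16

**Remarks and assumptions**

- Assumption: the (R,R)-lithium amide is taken to give the (S)-enol silane (by analogy with 4-tert-butylcyclohexanone), and the (S)-sulfinyl group to give the (R)-amine carbon through an open transition state; if either sense is reversed, the antipodal reagent is used.
- The enantiopure sulfinyl group turns any minor enantiomer of the carbocycle into diastereomers that are removed at 19.
- The 4-chlorobutyl chain is installed before the arm and rides through the key step as a spectator, because a late ketone alkylation would have to compete with two lactones and a carbamate. Its ring carbon is an epimer mixture (mainly trans to ethyl) until it becomes sp2 in step 22.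

**Route**

Step 1
Reactants: 1 4-ethylcyclohexanone
Product: 2 (S)-[(4-ethylcyclohex-1-en-1-yl)oxy]trimethylsilane
Conditions: lithium (R,R)-bis(1-phenylethyl)amide, LiCl, TMSCl (in situ), THF, −100 °C
Reagents that add atoms: chlorotrimethylsilane, C[Si](C)(C)Cl
Why: Enantiotopic α-deprotonation of the prochiral ketone by the C2-symmetric chiral lithium amide with in situ silyl trapping (asymmetric desymmetrisation) should fix the ethyl-bearing carbon as S.

Step 2
Reactants: 2 (S)-[(4-ethylcyclohex-1-en-1-yl)oxy]trimethylsilane
Product: 3 (S)-4-ethylcyclohex-2-en-1-one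
Conditions: Pd(OAc)2 (1.05 equiv), MeCN, rt
Reagents that add atoms: none
Why: Saegusa–Ito oxidation, in which Pd(II) adds to the silyl enol ether and β-hydride elimination gives the enone without touching the γ-stereocentre.

Step 3
Reactants: 3 (S)-4-ethylcyclohex-2-en-1-one
Product: 5 (4S,6S)-6-[(tert-butyldimethylsilyl)oxy]-4-ethylcyclohex-2-en-1-one, via silyl dienol ether 4 (not isolated)
Conditions: LDA, THF, −78 °C; TBSOTf; then mCPBA, NaHCO3, CH2Cl2–hexane, −20 °C
Reagents that add atoms: tert-butyldimethylsilyl triflate, CC(C)(C)[Si](C)(C)OS(=O)(=O)C(F)(F)F; mCPBA, OOC(=O)c1cccc(Cl)c1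
Why: Kinetic α′-deprotonation and O-silylation give the cross-conjugated dienol ether, whose enol ether bond is epoxidised and rearranges with silyl migration (Rubottom oxidation); axial entry of the oxidant on the half-chair with pseudo-equatorial ethyl should place the silyloxy group trans to ethyl, and the minor cis isomer is removed by chromatography.

Step 4
Reactants: 5 (4S,6S)-6-[(tert-butyldimethylsilyl)oxy]-4-ethylcyclohex-2-en-1-one; 6 allylmagnesium bromide
Product: 7 (1R,4S,6S)-1-allyl-6-[(tert-butyldimethylsilyl)oxy]-4-ethylcyclohex-2-en-1-ol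
Conditions: THF, −78 °C; aq. NH4Cl
Reagents that add atoms: none
Why: 1,2-Addition of the allyl Grignard reagent to the enone carbonyl anti to the pseudo-axial α-silyloxy group (Felkin–Anh) should set the tertiary carbinol carbon (R) with allyl cis to ethyl and OH trans to it.

Step 5
Reactants: 7 (1R,4S,6S)-1-allyl-6-[(tert-butyldimethylsilyl)oxy]-4-ethylcyclohex-2-en-1-ol
Product: 8 (1S,2R,5S)-2-allyl-5-ethylcyclohex-3-ene-1,2-diol
Conditions: TBAF, THF, 0 °C
Reagents that add atoms: none
Why: Fluoride-mediated cleavage of the secondary silyl ether frees the alcohol that is to become the ring ketone.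

Step 6
Reactants: 8 (1S,2R,5S)-2-allyl-5-ethylcyclohex-3-ene-1,2-diol
Product: 9 (2R,5S)-2-allyl-5-ethyl-2-hydroxycyclohex-3-en-1-one
Conditions: SO3·pyridine, DMSO, iPr2NEt, CH2Cl2, 0 °C
Reagents that add atoms: none
Why: Parikh–Doering oxidation converts the secondary alcohol into the ketone without touching the tertiary allylic alcohol and without glycol cleavage, and removes the auxiliary stereocentre.

Step 7
Reactants: 9 (2R,5S)-2-allyl-5-ethyl-2-hydroxycyclohex-3-en-1-one
Product: 10 (2R,5S)-2-allyl-5-ethyl-2-[(triethylsilyl)oxy]cyclohex-3-en-1-one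
Conditions: TESOTf, 2,6-lutidine, CH2Cl2, −78 °C
Reagents that add atoms: triethylsilyl triflate, CC[Si](CC)(CC)OS(=O)(=O)C(F)(F)F
Why: Silylation of the hindered tertiary hydroxyl with a silyl triflate blocks α-ketol rearrangement and, later, retro-aldol and β-elimination of the β-oxygenated aldehyde.

Step 8
Reactants: 10 (2R,5S)-2-allyl-5-ethyl-2-[(triethylsilyl)oxy]cyclohex-3-en-1-one; 11 1-chloro-4-iodobutane
Product: 12 (2R,5R)-2-allyl-6-(4-chlorobutyl)-5-ethyl-2-[(triethylsilyl)oxy]cyclohex-3-en-1-one (C6 epimers)
Conditions: LDA, THF, −78 °C; then 11, DMPU, −78 → −30 °C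
Reagents that add atoms: none
Why: Kinetic lithium enolate alkylation: the ketone can enolise only towards its CH2 side because the other α-carbon is fully substituted, iodide is displaced in preference to chloride, and the chain should enter mainly anti to the neighbouring ethyl group at a carbon whose configuration is lost later.

Step 9
Reactants: 12 (2R,5R)-2-allyl-6-(4-chlorobutyl)-5-ethyl-2-[(triethylsilyl)oxy]cyclohex-3-en-1-one
Product: 14 2-[(1R,4R)-5-(4-chlorobutyl)-4-ethyl-6-oxo-1-[(triethylsilyl)oxy]cyclohex-2-en-1-yl]acetaldehyde, via terminal diol 13 (not isolated)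
Conditions: OsO4 (cat.), (DHQD)2PHAL (cat.), NMO, acetone–H2O, 0 °C; then NaIO4, 0 °C
Reagents that add atoms: N-methylmorpholine N-oxide, C[N+]1([O-])CCOCC1
Why: Ligand-accelerated osmium dihydroxylation should select the monosubstituted terminal alkene over the cis ring alkene shielded by the adjacent fully substituted carbon, and periodate then cleaves the diol to the aldehyde (Lemieux–Johnson-type sequence).

Step 10
Reactants: 14 2-[(1R,4R)-5-(4-chlorobutyl)-4-ethyl-6-oxo-1-[(triethylsilyl)oxy]cyclohex-2-en-1-yl]acetaldehyde; 15 (S)-2-methylpropane-2-sulfinamide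
Product: 16 (S)-N-[(E)-2-{(1R,4R)-5-(4-chlorobutyl)-4-ethyl-6-oxo-1-[(triethylsilyl)oxy]cyclohex-2-en-1-yl}ethylidene]-2-methylpropane-2-sulfinamide
Conditions: CuSO4 (anhydrous), CH2Cl2, rt
Reagents that add atoms: none
Why: Condensation of the aldehyde with the sulfinamide over a mild dehydrating Lewis acid gives the (E)-sulfinimine, the hindered ring ketone being inert under these conditions.

Step 11
Reactants: 17 3-methylfuran-2(5H)-one
Product: 18 triisopropyl[(3-methylfuran-2-yl)oxy]silane
Conditions: TIPSOTf, Et3N, CH2Cl2, 0 °C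
Reagents that add atoms: triisopropylsilyl triflate, CC(C)[Si](C(C)C)(C(C)C)OS(=O)(=O)C(F)(F)F
Why: Soft enolisation and O-silylation of the butenolide give the aromatic 2-silyloxyfuran as the vinylogous nucleophile.

Step 12
Reactants: 16 (S,E)-sulfinimine; 18 triisopropyl[(3-methylfuran-2-yl)oxy]silane
Product: 19 (S)-N-[(1R)-2-{(1R,4R)-5-(4-chlorobutyl)-4-ethyl-6-oxo-1-[(triethylsilyl)oxy]cyclohex-2-en-1-yl}-1-[(2S)-4-methyl-5-oxo-2,5-dihydrofuran-2-yl]ethyl]-2-methylpropane-2-sulfinamide
Conditions: TMSOTf, CH2Cl2, −78 °C; aq. NaHCO3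
Reagents that add atoms: none
Why: Lewis-acid-promoted vinylogous Mukaiyama–Mannich addition through C5 of the silyloxyfuran by an open transition state: attack anti to the tert-butyl group of the s-cis sulfinimine should set the N-bearing carbon (R), and the antiperiplanar approach should give the anti (erythro) relationship to the new butenolide C5 (S).

Step 13
Reactants: 19 butenolide sulfinamide
Product: 20 (S)-N-[(1R)-2-{(1R,4R)-5-(4-chlorobutyl)-4-ethyl-6-oxo-1-[(triethylsilyl)oxy]cyclohex-2-en-1-yl}-1-[(2S,4S)-4-methyl-5-oxooxolan-2-yl]ethyl]-2-methylpropane-2-sulfinamide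
Conditions: [(Ph3P)CuH]6, toluene–THF, H2O (2 equiv), rt
Reagents that add atoms: none
Why: Conjugate reduction of the butenolide by the phosphine copper hydride leaves the isolated ring alkene, the hindered ketone and the alkyl chloride untouched, and protonation of the enolate anti to the C5 substituent should give the cis-3,5-disubstituted lactone.

Step 14
Reactants: 20 saturated lactone sulfinamide
Product: 22 tert-butyl N-[(1R)-2-{(1R,4R)-5-(4-chlorobutyl)-4-ethyl-1-hydroxy-6-oxocyclohex-2-en-1-yl}-1-[(2S,4S)-4-methyl-5-oxooxolan-2-yl]ethyl]carbamate, via aminium chloride 21 (not isolated)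
Conditions: HCl (dioxane), MeOH, 0 °C; concentrate; Boc2O, NaHCO3, THF–H2O, 0 °C
Reagents that add atoms: di-tert-butyl dicarbonate, CC(C)(C)OC(=O)OC(=O)OC(C)(C)C
Why: Methanolic HCl cleaves the N–S bond and the tertiary triethylsilyl ether while the amine stays protonated, so that it neither condenses with the ring ketone nor attacks the lactone, and Boc2O traps it as bicarbonate releases it (carbamate formation).

Step 15
Reactants: 22 Boc-amino lactone tertiary alcohol; 23 ethyl 1-propenyl ether
Product: 24 tert-butyl N-[(1R)-2-{(1R,4R)-1-(2-bromo-1-ethoxypropoxy)-5-(4-chlorobutyl)-4-ethyl-6-oxocyclohex-2-en-1-yl}-1-[(2S,4S)-4-methyl-5-oxooxolan-2-yl]ethyl]carbamate (all isomers at the acetal and C–Br carbons)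
Conditions: NBS, 23 (excess), CH2Cl2, −40 → 0 °C
Reagents that add atoms: N-bromosuccinimide, BrN1C(=O)CCC1=O
Why: Bromoalkoxylation of the enol ether (haloacetalisation): NBS turns the propenyl ether into a β-bromo oxocarbenium ion that the tertiary hydroxyl captures, giving the mixed bromoacetal as isomers at two carbons that are both erased later.

Step 16
Reactants: 24 mixed bromoacetal; 25 2,2,6,6-tetramethylpiperidin-1-oxyl (TEMPO)
Product: 26 cis-fused lactol ether carrying the alkoxyamine (2-ethoxy-3-methyl-hexahydrobenzofuranone core; mixture at acetal carbon, methyl-bearing carbon, C–O–N carbon and chlorobutyl carbon)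
Conditions: Bu3SnH and 25 (each added over 6 h), toluene (0.01 M), 80 °C
Reagents that add atoms: none
Why: The stannyl radical (formed when the nitroxyl abstracts hydrogen from Bu3SnH) takes bromine from the secondary C–Br in preference to the primary C–Cl; the radical at the future lactone α-carbon adds to the nearer alkene carbon, making the C–C bond to the ring-fusion carbon and closing the 2-ethoxytetrahydrofuran, and the cyclohexyl radical left at the future carbinol carbon combines with TEMPO to make the C–O bond. The closest known reaction type is the Ueno–Stork haloacetal cyclisation run under tin hydride–nitroxyl conditions, in which the cyclised radical is captured as its alkoxyamine. The one ring that closes does so in the 5-exo-trig mode, the only one open to a radical held by a two-atom O–C tether. The new ring-fusion stereocentre is set cis to the tertiary C–O bond because the tether reaches only the alkene face that carries this oxygen; the acetal, α- and carbinol carbons form as mixtures and are corrected later (oxidation to C=O, enolate protonation, oxidation–reduction). The step needs ring closure to outrun nitroxyl capture of the first radical, which is secured by the low stationary TEMPO concentration (slow addition, high dilution) and by the fast closure of a β-oxygenated radical onto an alkene held close by the fully substituted carbinol carbon.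

Step 17
Reactants: 26 alkoxyamine lactol ether
Product: 27 ring diketone lactol ether (new ketone between the ring-fusion CH and the ethyl-bearing CH; mixture at acetal, methyl-bearing and chlorobutyl carbons)
Conditions: mCPBA, CH2Cl2, 0 °C
Reagents that add atoms: none
Why: The peracid oxidises the alkoxyamine nitrogen and the N-oxide fragments by Cope-type elimination to the ketone and the hydroxylamine, so both carbinol epimers converge, while the acetal and the hindered older ketone should be inert without acid catalysis.

Step 18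
Reactants: 27 ring diketone lactol ether
Product: 28 (R)-carbinol lactol ether (OH trans to ethyl, cis to the lactol ring)
Conditions: LiAlH(Ot-Bu)3, THF, −78 → −40 °C
Reagents that add atoms: none
Why: Hydride reduction with a hindered alkoxyaluminium hydride is expected at the newer ketone (both flanks CH) in preference to the older one wedged between a fully substituted carbon and the chlorobutyl-bearing CH, and from the convex face anti to the axial ring-fusion C–C bond (Felkin–Anh, axial attack), which should give the equatorial (R)-alcohol.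

Step 19
Reactants: 28 (R)-carbinol lactol ether
Product: 29 tert-butyldimethylsilyl ether of 28
Conditions: TBSCl, imidazole, DMAP (cat.), DMF, 45 °C
Reagents that add atoms: tert-butyldimethylsilyl chloride, CC(C)(C)[Si](C)(C)Cl
Why: Silylation protects the carbinol from re-oxidation in the next step and from translactonisation onto the cis lactone carbonyl that is about to be formed.

Step 20
Reactants: 29 silyl ether lactol ether
Product: 30 cis-fused γ-lactone (mixture at the lactone α-carbon and the chlorobutyl carbon)
Conditions: CrO3, H2SO4, H2O, acetone, 0 °C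
Reagents that add atoms: water, O
Why: Jones oxidation: the acidic medium hydrolyses the ethyl lactol ether and chromic acid oxidises the lactol to the γ-lactone in one operation, which removes the acetal stereocentre, while the hindered secondary silyl ether and the carbamate should survive the short exposure at 0 °C.

Step 21
Reactants: 30 γ-lactone α-epimer mixture
Product: 31 γ-lactone with (R)-α-methyl (methyl cis to the carbinol-bearing ring carbon)
Conditions: LDA (5 equiv), THF, −78 °C; then 2,6-di-tert-butyl-4-methylphenol, −78 °C; aq. NH4Cl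
Reagents that add atoms: none
Why: Enolate formation and kinetic protonation: the hindered phenol should protonate the fused lactone enolate from the face opposite the cyclohexane ring, placing methyl on the concave side, while the arm lactone enolate is protonated anti to its C5 substituent (cis retained) and the ketone enolate, which can form only at the chlorobutyl carbon, is simply re-protonated.

Step 22
Reactants: 31 (R)-α-methyl lactone
Product: 34 O-tert-butyldimethylsilyl ether of the target, via ammonium trifluoroacetate 32 (not isolated), via cyclic imine 33 (not isolated)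
Conditions: TFA, CH2Cl2, 0 °C; evaporate; 4 Å MS, MeCN, 50 °C; then NaI (cat.), iPr2NEt, 70 °C
Reagents that add atoms: none
Why: Acidolysis frees the amine as its salt, which under the residual acid condenses with the ring ketone to the five-membered cyclic imine before it can attack the neighbouring lactone as a free base, and the imine nitrogen then displaces the primary halide (intramolecular N-alkylation of an ω-haloalkyl ketimine) to close the seven-membered ring, the iminium losing its only α-proton to give the tetrasubstituted enamine.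

Step 23
Reactants: 34 O-silyl ether of the target
Product: 35 CNP0154902.3 (target)
Conditions: HF·pyridine, pyridine–THF, 0 °C → rt
Reagents that add atoms: none
Why: Buffered fluoride desilylation frees the secondary hydroxyl under non-basic conditions that should not promote translactonisation or harm the enamine.

**Compound list**

1 | 4-ethylcyclohexanone | CCC1CCC(=O)CC1 | starting material
2 | (S)-[(4-ethylcyclohex-1-en-1-yl)oxy]trimethylsilane | CC[C@H]1CCC(O[Si](C)(C)C)=CC1 | intermediate
3 | (S)-4-ethylcyclohex-2-en-1-one | CC[C@H]1CCC(=O)C=C1 | intermediate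
4 | (S)-tert-butyl[(5-ethylcyclohexa-1,3-dien-2-yl)oxy]dimethylsilane | CC[C@H]1CC=C(O[Si](C)(C)C(C)(C)C)C=C1 | intermediate
5 | (4S,6S)-6-[(tert-butyldimethylsilyl)oxy]-4-ethylcyclohex-2-en-1-one | CC[C@H]1C[C@H](O[Si](C)(C)C(C)(C)C)C(=O)C=C1 | intermediate
6 | allylmagnesium bromide | C=CC[Mg]Br | starting material
7 | (1R,4S,6S)-1-allyl-6-[(tert-butyldimethylsilyl)oxy]-4-ethylcyclohex-2-en-1-ol | CC[C@H]1C[C@H](O[Si](C)(C)C(C)(C)C)[C@@](O)(CC=C)C=C1 | intermediate
8 | (1S,2R,5S)-2-allyl-5-ethylcyclohex-3-ene-1,2-diol | CC[C@H]1C[C@H](O)[C@@](O)(CC=C)C=C1 | intermediate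
9 | (2R,5S)-2-allyl-5-ethyl-2-hydroxycyclohex-3-en-1-one | CC[C@H]1CC(=O)[C@@](O)(CC=C)C=C1 | intermediate
10 | (2R,5S)-2-allyl-5-ethyl-2-[(triethylsilyl)oxy]cyclohex-3-en-1-one | CC[C@H]1CC(=O)[C@@](O[Si](CC)(CC)CC)(CC=C)C=C1 | intermediate
11 | 1-chloro-4-iodobutane | ClCCCCI | starting material
12 | (2R,5R)-2-allyl-6-(4-chlorobutyl)-5-ethyl-2-[(triethylsilyl)oxy]cyclohex-3-en-1-one, C6 epimers | CC[C@H]1C(CCCCCl)C(=O)[C@@](O[Si](CC)(CC)CC)(CC=C)C=C1 | intermediate
13 | 2,3-dihydroxypropyl analogue of 12 (terminal diol, epimers at the side-chain carbinol) | CC[C@H]1C(CCCCCl)C(=O)[C@@](O[Si](CC)(CC)CC)(CC(O)CO)C=C1 | intermediate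
14 | 2-[(1R,4R)-5-(4-chlorobutyl)-4-ethyl-6-oxo-1-[(triethylsilyl)oxy]cyclohex-2-en-1-yl]acetaldehyde | CC[C@H]1C(CCCCCl)C(=O)[C@@](O[Si](CC)(CC)CC)(CC=O)C=C1 | intermediate
15 | (S)-2-methylpropane-2-sulfinamide | CC(C)(C)[S@](=O)N | starting material
16 | (S,E)-N-sulfinyl aldimine of 14 | CC[C@H]1C(CCCCCl)C(=O)[C@@](O[Si](CC)(CC)CC)(C/C=N/[S@@](=O)C(C)(C)C)C=C1 | intermediate
17 | 3-methylfuran-2(5H)-one | CC1=CCOC1=O | starting material
18 | triisopropyl[(3-methylfuran-2-yl)oxy]silane | Cc1ccoc1O[Si](C(C)C)(C(C)C)C(C)C | intermediate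
19 | anti vinylogous Mannich adduct: (S)-sulfinamide, N-bearing carbon R, butenolide C5 S | CC[C@H]1C(CCCCCl)C(=O)[C@@](O[Si](CC)(CC)CC)(C[C@@H](N[S@@](=O)C(C)(C)C)[C@@H]2C=C(C)C(=O)O2)C=C1 | intermediate
20 | saturated (3S,5S)-lactone sulfinamide | CC[C@H]1C(CCCCCl)C(=O)[C@@](O[Si](CC)(CC)CC)(C[C@@H](N[S@@](=O)C(C)(C)C)[C@@H]2C[C@H](C)C(=O)O2)C=C1 | intermediate
21 | aminium chloride of the desilylated amino lactone | CC[C@H]1C(CCCCCl)C(=O)[C@@](O)(C[C@@H]([NH3+])[C@@H]2C[C@H](C)C(=O)O2)C=C1.[Cl-] | intermediate
22 | tert-butyl N-[(1R)-2-{(1R,4R)-5-(4-chlorobutyl)-4-ethyl-1-hydroxy-6-oxocyclohex-2-en-1-yl}-1-[(2S,4S)-4-methyl-5-oxooxolan-2-yl]ethyl]carbamate | CC[C@H]1C(CCCCCl)C(=O)[C@@](O)(C[C@@H](NC(=O)OC(C)(C)C)[C@@H]2C[C@H](C)C(=O)O2)C=C1 | intermediate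
23 | ethyl 1-propenyl ether (E/Z) | CC=COCC | starting material
24 | 2-bromo-1-ethoxypropyl mixed acetal of 22 (isomers at acetal carbon and C–Br) | CC[C@H]1C(CCCCCl)C(=O)[C@](C[C@@H](NC(=O)OC(C)(C)C)[C@@H]2C[C@H](C)C(=O)O2)(OC(OCC)C(C)Br)C=C1 | intermediate
25 | 2,2,6,6-tetramethylpiperidin-1-oxyl | CC1(C)CCCC(C)(C)N1[O] | starting material
26 | cis-fused lactol ether with TEMPO-capped carbinol carbon (mixture at acetal, methyl-bearing, C–O–N and chlorobutyl carbons) | CC[C@H]1C(CCCCCl)C(=O)[C@]2(C[C@@H](NC(=O)OC(C)(C)C)[C@@H]3C[C@H](C)C(=O)O3)OC(OCC)C(C)[C@@H]2C1ON1C(C)(C)CCCC1(C)C | intermediate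
27 | diketone lactol ether | CC[C@H]1C(CCCCCl)C(=O)[C@]2(C[C@@H](NC(=O)OC(C)(C)C)[C@@H]3C[C@H](C)C(=O)O3)OC(OCC)C(C)[C@@H]2C1=O | intermediate
28 | (R)-carbinol lactol ether | CC[C@H]1C(CCCCCl)C(=O)[C@]2(C[C@@H](NC(=O)OC(C)(C)C)[C@@H]3C[C@H](C)C(=O)O3)OC(OCC)C(C)[C@@H]2[C@@H]1O | intermediate
29 | O-tert-butyldimethylsilyl ether of 28 | CC[C@H]1C(CCCCCl)C(=O)[C@]2(C[C@@H](NC(=O)OC(C)(C)C)[C@@H]3C[C@H](C)C(=O)O3)OC(OCC)C(C)[C@@H]2[C@@H]1O[Si](C)(C)C(C)(C)C | intermediate
30 | cis-fused γ-lactone, α-methyl epimers | CC[C@H]1C(CCCCCl)C(=O)[C@]2(C[C@@H](NC(=O)OC(C)(C)C)[C@@H]3C[C@H](C)C(=O)O3)OC(=O)C(C)[C@@H]2[C@@H]1O[Si](C)(C)C(C)(C)C | intermediate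
31 | cis-fused γ-lactone, (R)-α-methyl | CC[C@H]1C(CCCCCl)C(=O)[C@]2(C[C@@H](NC(=O)OC(C)(C)C)[C@@H]3C[C@H](C)C(=O)O3)OC(=O)[C@H](C)[C@@H]2[C@@H]1O[Si](C)(C)C(C)(C)C | intermediate
32 | ammonium trifluoroacetate of the amino ketone | CC[C@H]1C(CCCCCl)C(=O)[C@]2(C[C@@H]([NH3+])[C@@H]3C[C@H](C)C(=O)O3)OC(=O)[C@H](C)[C@@H]2[C@@H]1O[Si](C)(C)C(C)(C)C.[O-]C(=O)C(F)(F)F | intermediate
33 | spiro-fused cyclic imine (1-pyrroline) with 4-chlorobutyl arm | CC[C@H]1C(CCCCCl)C2=N[C@@H]([C@@H]3C[C@H](C)C(=O)O3)C[C@]24OC(=O)[C@H](C)[C@@H]4[C@@H]1O[Si](C)(C)C(C)(C)C | intermediate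
34 | O-tert-butyldimethylsilyl ether of the target | CC[C@H]1C2=C3N(CCCC2)[C@@H]([C@@H]2C[C@H](C)C(=O)O2)C[C@]32OC(=O)[C@H](C)[C@@H]2[C@@H]1O[Si](C)(C)C(C)(C)C | intermediate
35 | CNP0154902.3 | CC[C@H]1C2=C3N(CCCC2)[C@@H]([C@@H]2C[C@H](C)C(=O)O2)C[C@]32OC(=O)[C@H](C)[C@@H]2[C@@H]1O | target

**Step count**

Total: 23 steps. Longest linear sequence: 22 steps (steps 1–10 and 12–23; step 11 is the one-step side branch to 18).

**Steps most likely to fail**

1. Step 16 (key step). The nitroxyl may capture the first-formed secondary radical before it closes the ring, or the ring radical may be diverted by 1,5-hydrogen transfer from the carbamate-bearing CH, so that little cyclised alkoxyamine is obtained. Fallback: starting from 24, the haloacetal cyclisation is run with dioxygen instead of the nitroxyl as the trap (Bu3SnH added slowly, dry air, toluene, 0 °C), which should give the ring hydroperoxides F1 as a mixture; triphenylphosphine reduces them in the same flask to the epimeric carbinols F2, and Dess–Martin oxidation of F2 gives diketone 27, where the route is rejoined.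

2. Step 18. Hydride may be delivered to the wrong face of the new ketone (the angular arm and the ring-fusion C–C bond shield opposite faces), or the α-oxygenated older ketone may be reduced as well. Fallback: starting from 26, the N–O bond is cleaved reductively (Zn, AcOH–THF–H2O, 50 °C) without passing through the ketone; the (R)-carbinol so obtained is 28 itself, and its (S)-epimer F3 is inverted by a Mitsunobu reaction with 4-nitrobenzoic acid (DIAD, PPh3) to the 4-nitrobenzoate F4, whose methanolysis (K2CO3, MeOH, 0 °C) also gives 28.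

3. Step 15. The hindered, hydrogen-bonded tertiary α-ketol hydroxyl may capture the bromo oxocarbenium ion too slowly, so that NBS is consumed at the carbamate N–H or the ring alkene. Fallback: starting from 23, bromine (CH2Cl2, −78 °C) gives 1,2-dibromo-1-ethoxypropane F5, and alcohol 22 is O-alkylated with an excess of F5 in the presence of N,N-dimethylaniline (CH2Cl2, −78 → 0 °C), an α-halo ether substitution that needs no N-bromo reagent, to give 24.

**Further compounds**

F1 | step 16 | ring hydroperoxides of the cis-fused lactol ether (mixture at acetal, methyl-bearing, C–OOH and chlorobutyl carbons) | CC[C@H]1C(CCCCCl)C(=O)[C@]2(C[C@@H](NC(=O)OC(C)(C)C)[C@@H]3C[C@H](C)C(=O)O3)OC(OCC)C(C)[C@@H]2C1OO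
F2 | step 16 | epimeric ring carbinols of the cis-fused lactol ether | CC[C@H]1C(CCCCCl)C(=O)[C@]2(C[C@@H](NC(=O)OC(C)(C)C)[C@@H]3C[C@H](C)C(=O)O3)OC(OCC)C(C)[C@@H]2C1O
F3 | step 18 | (S)-carbinol epimer of 28 | CC[C@H]1C(CCCCCl)C(=O)[C@]2(C[C@@H](NC(=O)OC(C)(C)C)[C@@H]3C[C@H](C)C(=O)O3)OC(OCC)C(C)[C@@H]2[C@H]1O
F4 | step 18 | 4-nitrobenzoate of 28 | CC[C@H]1C(CCCCCl)C(=O)[C@]2(C[C@@H](NC(=O)OC(C)(C)C)[C@@H]3C[C@H](C)C(=O)O3)OC(OCC)C(C)[C@@H]2[C@@H]1OC(=O)c1ccc(cc1)[N+](=O)[O-]
F5 | step 15 | 1,2-dibromo-1-ethoxypropane | CCOC(Br)C(C)Br
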